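The runs come from a simulation for substances that don't exist; the scatter is artificial.

- Should you dry the next flask or leave its protic impurity at 0.0800 M? Its charge, the earlier runs and what is asked stand here:

in all of them: substrate 0.16 M

|  | first nucleophile | protic impurity | solid second nucleophile | remark | time |
|---|---|---|---|---|---|
| ash | 1 equiv | 0.054 M | 2 equiv | run made earlier |  |
| maple | 1 equiv | 0.12 M | 2 equiv | run made earlier |  |
| oak | 0.50 equiv | 0.080 M | 2 equiv | run made earlier |  |
| flask | 1.00 equiv | 0.0800 M | 2.00 equiv |  | 80 min |

| run | time / min | target / % | substrate / % |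
|---|---|---|---|
| ash | 5.00 | 6.5 | 94.7 |
| ash | 12.0 | 12.9 | 86.2 |
| ash | 30.0 | 29.0 | 70.9 |
| ash | 60.0 | 47.1 | 52.0 |
| maple | 15.0 | 16.6 | 84.1 |
| maple | 30.0 | 29.3 | 70.7 |
| maple | 50.0 | 40.2 | 57.5 |
| maple | 60.0 | 45.2 | 51.9 |
| oak | 15.0 | 13.1 | 86.7 |
| oak | 30.0 | 21.4 | 78.2 |
| oak | 50.0 | 30.9 | 68.7 |
| oak | 60.0 | 33.0 | 64.9 |

(standard deviation of a reading: 0.5 percentage points)

1. amount of target in percent of the substrate charged, at 8.0 min, 25 min, 50 min and 80 min

- given per volume of solution although it is solid: solid second nucleophile
- steps under discussion: second nucleophile + intermediate -> other capture product; substrate <-> intermediate; first nucleophile + protic impurity -> quenched reagent; first nucleophile + intermediate -> target; solid second nucleophile <-> second nucleophile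
- at the start none of the solid second nucleophile is in solution

- Count half-lives. Let τ be the substrate half-life, the time in which the substrate would halve if its loss stayed first-order, read from one reading as time × ln(2) / ln(charged/left). The ash reading of 52.0% left at 60.0 min gives τ = 63.6 min.
- Test τ on maple, which holds 2.22 times the impurity of ash. The count predicts 52.0% substrate left at 60.0 min, and maple reads 51.9%. The substrate readings of ash and maple there differ by 0.1 percentage points, against a scatter of 0.5 points per reading, and both runs hold 1 equiv of first nucleophile, so this pair tests the impurity and not the first nucleophile.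
- Impurity costs little target in these runs: at 60.0 min, ash reads 47.1% and maple 45.2%, a gap of 1.9 points for 0.0660 M of impurity. The flask's charge lies between the two, so I would leave it undried.
- The asked time is 1.26 half-lives. Ash's substrate and target at 60.0 min add up to 99.1%, so I take target as the substrate gone, which gives 8.35%, 23.9%, 42.0% and 58.2%.
- The forecast says 8.9%, 24.8%, 41% and 52.5%, reasoning that “The flask sits between ash and maple, so early target should track them”, and its last figure is lower than mine.
- The flask gives 9.06%, 25.0%, 41.7% and 54.7%.

    second nucleophile + intermediate → other capture product (k = 1300 M⁻¹ h⁻¹)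
    substrate ⇌ intermediate (K = 0.00730, k = 1.00 h⁻¹)
    first nucleophile + protic impurity → quenched reagent (k = 2.10 M⁻¹ h⁻¹)
    first nucleophile + intermediate → target (k = 2400 M⁻¹ h⁻¹)
    solid second nucleophile ⇌ second nucleophile, rate k5*(cs5 - [second nucleophile]) while solid is left; crystals form when [second nucleophile] > cs5 (solubility = 13.0 mM, k = 0.930 h⁻¹)

- My last figure was higher than the flask's by 3.5 points, and at 80.0 min the flask still holds 43.7% substrate, where the count allowed 41.8%. That amount puts τ for this flask at 67.0 min, longer than the 63.6 min from ash. Oak, charged with 0.50 equiv of first nucleophile, reads 64.9% substrate at 60.0 min, which is a τ of 96.2 min.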